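Start by deciding to count what the columns leave out.

| setting | north | south-east | south-west | flask |
|---|---|---|---|---|
| substrate | 0.78 M | 0.78 M | 1.6 M | 0.78 M |
| partner | 0.57 M | 1.3 M | 0.858 M | 0.858 M |
| remark | run made earlier | run made earlier | run made earlier |  |
| time |  |  |  | 12 min |

- north (time / min: isomer of the product / %, target / %, substrate / %): 0.833: 2.5, 10.6, 69.7; 2.50: 4.3, 14.3, 48.4; 4.00: 4.3, 14.1, 40.7; 6.00: 1.0, 12.6, 35.9; 10.0: 3.3, 13.4, 35.5; 12.0: 3.9, 13.3, 34.5
- south-east (time / min: isomer of the product / %, target / %, substrate / %): 0.833: 2.1, 20.8, 61.9; 2.50: 8.5, 29.8, 39.3; 4.00: 6.2, 31.1, 32.6; 6.00: 6.8, 29.9, 27.0; 10.0: 9.1, 28.3, 26.3; 12.0: 8.1, 27.9, 26.2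
- south-west (time / min: isomer of the product / %, target / %, substrate / %): 2.50: 4.1, 16.2, 45.7; 5.00: 6.1, 16.5, 35.9; 8.00: 2.2, 16.3, 34.3; 10.0: 3.6, 16.6, 34.1; 12.0: 4.2, 17.2, 33.8

(readings scatter by 1 percentage point)

- share of isomer of the product in isomer of the product plus target at 2.0 s
- share of isomer of the product in isomer of the product plus target at 12 min
- which of isomer of the product and target there is more of at 12 min



Take the fraction of the charge missing from substrate, target and isomer of the product, and divide it by the substrate fraction. At 12.0 min the north, south-east and south-west runs read 1.40, 1.44 and 1.33, although their charges differ. Their mean, 1.39, is the hidden ratio. I read it as the substrate turning reversibly into something unseen, with the isomer growing from that.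

Now take the time scales in turn, shortest first. At 0.833 min the ratio already reads 0.247 in the north run and 0.246 in the south-east run, while isomer over target reads 0.236 and 0.101. On a ramp from zero, isomer over target follows the ramp's mean, half its end value, so it scales with time. Scaling the mean of those two readings down to 2.0 s gives 0.00674, which is a share of 0.669% in the flask.

By 6.00 min the north substrate has nearly stopped falling, at 35.9%, and the ramp has finished. For 12 min I take the mean of the last shares, 21.6%, with target ahead.

The forecast gives 15% at 2.0 s, far above my figure, on what it calls weak evidence for “a lower kinetic share with slow isomerisation”, and 21% at 12 min with target ahead.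

The flask gives 0.714% and 22.1%, with target ahead.

    substrate ⇌ other conformer (K = 1.40, k = 0.00490 s⁻¹)
    substrate + partner → target (k = 0.00640 M⁻¹ s⁻¹)
    partner + other conformer → isomer of the product (k = 0.00950 M⁻¹ s⁻¹)
    partner → decomposed reagent (k = 0.0150 s⁻¹)

Partner's decomposition reaches half of its turnover by 0.590 min, sooner than the 1.38 min relaxation half-life of substrate and other conformer. Partner, the limiting reagent, stands at 0.0865% of its charge in this flask at 6.00 min. The hidden ratio, an equilibrium constant read from the runs, splits what is not product: in this flask at 12 min it gives 30.9% substrate, and the flask holds 30.9%. In the neighbouring flask with 2.1 M of partner it gives 19.3%, and that flask holds 19.2%.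

The runs stem from a simulated flask on assumed constants, and the scatter is random.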